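**Retrosynthetic overview**
1. Target 24 comes from 23 by removal of the two ring B MOM ethers.
2. The route rests on ring A: C5(OH)–C6(prenyl)–C7(OH)–C8(prenyl) (flavone numbering) alternate oxygen and prenyl like a doubly prenylated polyketide chain, and ring C is a 4-pyranone whose C8a and C4a can carry that chain and an ester. Ring A is therefore cut at C5–C6, an intramolecular Claisen condensation of the C6 ketone enolate onto the C5 ester of 20.
3. 20 comes from pyranone ester 9 by lateral prenylation (sets C8 and its prenyl) and then lateral acylation with Weinreb amide 18 (brings C7, C6 and the second prenyl).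
4. Ring C (9) comes from methyl acetoacetate 6 and arylpropiolic acid 5 by C-acylation and 6-endo-dig oxa-Michael closure; 5 comes from 2,4-dihydroxybenzaldehyde 1, and 18 from the Johnson–Claisen ester 17.
5. Ring order: ring B (purchased), then ring C (step 4), then ring A (step 9).

Key step: step 9

Remark: ring A atoms are numbered C5–C8 as in the flavone throughout; 20 and 22 each carry one sp3 center that is racemic and is erased on aromatization, so no stereocontrol is needed and the target has no stereocenter.

**Step 1**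
Reactants: 1 2,4-dihydroxybenzaldehyde
Product: 2 2,4-bis(methoxymethoxy)benzaldehyde
Conditions: MOMCl (3 equiv), i-Pr2NEt (4 equiv), CH2Cl2, 0 °C to 40 °C
Reagents that add atoms: chloromethyl methyl ether, COCCl
Why: O-alkylation of both phenols (Williamson-type acetal formation); excess reagent and gentle warming should overcome the hydrogen bond of the 2-OH to the aldehyde.

**Step 2**
Reactants: 2 2,4-bis(methoxymethoxy)benzaldehyde
Product: 3 1-ethynyl-2,4-bis(methoxymethoxy)benzene
Conditions: dimethyl (1-diazo-2-oxopropyl)phosphonate, K2CO3, MeOH, 0 °C to rt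
Reagents that add atoms: dimethyl (1-diazo-2-oxopropyl)phosphonate, COP(=O)(OC)C(=[N+]=[N-])C(C)=O
Why: Ohira–Bestmann (Seyferth–Gilbert) homologation, in which methanolysis frees the diazomethylphosphonate anion, olefination and loss of N2 with 1,2-shift give the terminal alkyne under mild base that MOM ethers tolerate.

**Step 3**
Reactants: 3 1-ethynyl-2,4-bis(methoxymethoxy)benzene
Product: 5 3-[2,4-bis(methoxymethoxy)phenyl]prop-2-ynoic acid, via lithium arylacetylide 4 (not isolated)
Conditions: n-BuLi (1.05 equiv), THF, −78 °C; CO2, −78 °C to 0 °C; cold 1 M HCl to pH 3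
Reagents that add atoms: carbon dioxide, O=C=O
Why: Deprotonation of the terminal alkyne is far faster than ring lithiation at −78 °C, and carboxylation of the acetylide gives the propiolic acid, with a brief cold acidification that should spare the MOM ethers.

**Step 4**
Reactants: 5 3-[2,4-bis(methoxymethoxy)phenyl]prop-2-ynoic acid; 6 methyl acetoacetate
Product: 9 methyl 6-[2,4-bis(methoxymethoxy)phenyl]-2-methyl-4-oxo-4H-pyran-3-carboxylate, via arylpropioloyl chloride 7 (not isolated), via acyclic ynone keto ester 8 (not isolated)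
Conditions: 1-chloro-N,N,2-trimethylprop-1-en-1-amine (1.0 equiv), CH2Cl2, 0 °C to rt; then added to 6, MgCl2, pyridine, CH2Cl2, 0 °C to rt; then Et3N (0.2 equiv), 40 °C
Reagents that add atoms: none
Why: The acid chloride forms under neutral conditions that spare the MOM ethers, the chelated magnesium enolate of 6 is C-acylated (Rathke acylation), and the enol oxygen of the acetyl group then adds to the ynone β-carbon in a 6-endo-dig oxa-Michael closure of ring C, the classical γ-pyranone synthesis from arylpropioloyl chlorides and β-keto esters.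

**Step 5**
Reactants: 9 methyl 6-[2,4-bis(methoxymethoxy)phenyl]-2-methyl-4-oxo-4H-pyran-3-carboxylate; 10 prenyl bromide (1-bromo-3-methylbut-2-ene)
Product: 12 methyl 6-[2,4-bis(methoxymethoxy)phenyl]-2-(4-methylpent-3-en-1-yl)-4-oxo-4H-pyran-3-carboxylate, via lithium dienolate 11 (not isolated)
Conditions: LiN(SiMe3)2 (1.05 equiv), THF, −78 °C; then 10, −78 °C to −20 °C
Reagents that add atoms: none
Why: Lateral (vinylogous) deprotonation of the 2-methyl group and SN2 alkylation at the exocyclic carbon, which restores the pyranone; the 6-aryl group leaves a single lateral site and a slight deficit of base should limit double alkylation.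

**Step 6**
Reactants: 13 2-methylbut-3-en-2-ol; 14 triethyl orthoacetate
Product: 17 ethyl 5-methylhex-4-enoate, via mixed orthoester 15 (not isolated), via ketene acetal 16 (not isolated)
Conditions: EtCO2H (cat.), neat, 140 °C, EtOH distilled off
Reagents that add atoms: none
Why: Johnson–Claisen rearrangement, in which orthoester exchange and loss of ethanol give the ketene acetal and its [3,3] shift delivers the γ,δ-unsaturated ester with the trisubstituted (prenyl-type) alkene.

**Step 7**
Reactants: 17 ethyl 5-methylhex-4-enoate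
Product: 18 N-methoxy-N,5-dimethylhex-4-enamide
Conditions: MeNH(OMe)·HCl (1.5 equiv), i-PrMgCl (3.0 equiv), THF, −20 °C to 0 °C; aq. NH4Cl
Reagents that add atoms: N,O-dimethylhydroxylamine hydrochloride, CNOC.Cl
Why: Aminolysis of the ester by the magnesium amide made in the flask (Weinreb amide formation); the isolated alkene is inert.

**Step 8**
Reactants: 12 methyl 6-[2,4-bis(methoxymethoxy)phenyl]-2-(4-methylpent-3-en-1-yl)-4-oxo-4H-pyran-3-carboxylate; 18 N-methoxy-N,5-dimethylhex-4-enamide
Product: 20 methyl 6-[2,4-bis(methoxymethoxy)phenyl]-2-(2,10-dimethyl-6-oxoundeca-2,9-dien-5-yl)-4-oxo-4H-pyran-3-carboxylate (racemic, enolizable), via lithium dienolate 19 (not isolated)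
Conditions: LiN(SiMe3)2 (1.1 equiv), THF, −78 °C; then 18 (1.3 equiv), −78 °C to 0 °C; aq. NH4Cl
Reagents that add atoms: none
Why: Claisen-type C-acylation of the lateral dienolate by the Weinreb amide, whose chelated tetrahedral adduct should persist until the quench so that the acidic product neither protonates unreacted dienolate nor cyclizes early; the new sp3 center (C8) forms racemic and is lost in step 9.

**Step 9**
Reactants: 20 methyl 6-[2,4-bis(methoxymethoxy)phenyl]-2-(2,10-dimethyl-6-oxoundeca-2,9-dien-5-yl)-4-oxo-4H-pyran-3-carboxylate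
Product: 23 2-[2,4-bis(methoxymethoxy)phenyl]-5,7-dihydroxy-6,8-bis(3-methylbut-2-en-1-yl)-4H-chromen-4-one, via dilithium dianion 21 (not isolated), via 6H-keto tautomer 22 (not isolated)
Conditions: LiN(i-Pr)2 (3.0 equiv), THF, −78 °C to 0 °C; aq. NH4Cl
Reagents that add atoms: none
Why: The first equivalent of base removes the most acidic proton at C8 (flanked by the C7 ketone and vinylogous to the pyranone carbonyl and the ester) to give an extended enolate, the second can then only deprotonate the C6 methylene to give dianion 21, whose terminal C6 carbanion adds to the ester carbon C5; loss of methoxide gives 22, and the third equivalent (or the methoxide) removes the now doubly activated C6–H so that the ring ends as the diphenoxide of 23. The closest known reaction type is the Dieckmann-type intramolecular Claisen condensation of 4-pyranone-masked β-polyketo esters to phloroglucinol-type rings. Ring A closes in a 6-(enolexo)-exo-trig mode, C6 onto the ester carbon with the C5=O bond exocyclic to the new ring. No stereocenter remains, since the sp3 centers at C8 of 20 and at C6 of 22 are racemic and are erased on aromatization. The step needs C–C bond formation from C6 and not enolization at C8 alone or O-acylation by the C7 enolate oxygen (which would give a fused 2-pyranone); parking C8 as its enolate leaves C6 as the only site for the second deprotonation, the pyranone C2=C3 bond holds chain and ester cis on adjacent sp2 carbons, and the product is drained irreversibly as the aromatic diphenoxide whose 5-OH hydrogen-bonds to C4=O after work-up.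

**Step 10**
Reactants: 23 2-[2,4-bis(methoxymethoxy)phenyl]-5,7-dihydroxy-6,8-bis(3-methylbut-2-en-1-yl)-4H-chromen-4-one
Product: 24 2-(2,4-dihydroxyphenyl)-5,7-dihydroxy-6,8-bis(3-methylbut-2-en-1-yl)-4H-chromen-4-one (CNP0150533.0)
Conditions: 3 M aq. HCl, MeOH, 45 °C, stopped at full conversion
Reagents that add atoms: none
Why: Acid-catalyzed transacetalization of the two aryl MOM ethers to methanol; dilute acid, moderate temperature and short exposure should leave the prenyl groups uncyclized.

**Compound list**
1 | 2,4-dihydroxybenzaldehyde | O=Cc1ccc(O)cc1O | starting material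
2 | 2,4-bis(methoxymethoxy)benzaldehyde | COCOc1ccc(C=O)c(OCOC)c1 | intermediate
3 | 1-ethynyl-2,4-bis(methoxymethoxy)benzene | C#Cc1ccc(OCOC)cc1OCOC | intermediate
4 | lithium [2,4-bis(methoxymethoxy)phenyl]ethynide | [Li+].[C-]#Cc1ccc(OCOC)cc1OCOC | intermediate (not isolated)
5 | 3-[2,4-bis(methoxymethoxy)phenyl]prop-2-ynoic acid | OC(=O)C#Cc1ccc(OCOC)cc1OCOC | intermediate
6 | methyl acetoacetate (methyl 3-oxobutanoate) | COC(=O)CC(C)=O | starting material
7 | 3-[2,4-bis(methoxymethoxy)phenyl]prop-2-ynoyl chloride | O=C(Cl)C#Cc1ccc(OCOC)cc1OCOC | intermediate (not isolated)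
8 | methyl 2-acetyl-5-[2,4-bis(methoxymethoxy)phenyl]-3-oxopent-4-ynoate | COC(=O)C(C(C)=O)C(=O)C#Cc1ccc(OCOC)cc1OCOC | intermediate (not isolated)
9 | methyl 6-[2,4-bis(methoxymethoxy)phenyl]-2-methyl-4-oxo-4H-pyran-3-carboxylate | COC(=O)c1c(C)oc(-c2ccc(OCOC)cc2OCOC)cc1=O | intermediate
10 | prenyl bromide (1-bromo-3-methylbut-2-ene) | CC(C)=CCBr | starting material
11 | lithium dienolate of 9 (lateral anion at the 2-methyl group, drawn as the 4-oxido-2-methylidene form) | [Li+].C=C1OC(c2ccc(OCOC)cc2OCOC)=CC([O-])=C1C(=O)OC | intermediate (not isolated)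
12 | methyl 6-[2,4-bis(methoxymethoxy)phenyl]-2-(4-methylpent-3-en-1-yl)-4-oxo-4H-pyran-3-carboxylate | COC(=O)c1c(CCC=C(C)C)oc(-c2ccc(OCOC)cc2OCOC)cc1=O | intermediate
13 | 2-methylbut-3-en-2-ol | CC(C)(O)C=C | starting material
14 | triethyl orthoacetate (1,1,1-triethoxyethane) | CCOC(C)(OCC)OCC | starting material
15 | 3-(1,1-diethoxyethoxy)-3-methylbut-1-ene (mixed orthoester) | CCOC(C)(OCC)OC(C)(C)C=C | intermediate (not isolated)
16 | 3-[(1-ethoxyethenyl)oxy]-3-methylbut-1-ene (ketene acetal) | CCOC(=C)OC(C)(C)C=C | intermediate (not isolated)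
17 | ethyl 5-methylhex-4-enoate | CCOC(=O)CCC=C(C)C | intermediate
18 | N-methoxy-N,5-dimethylhex-4-enamide | CON(C)C(=O)CCC=C(C)C | intermediate
19 | lithium dienolate of 12 (lateral anion, drawn as the 4-oxido-2-ylidene form) | [Li+].CC(C)=CCC=C1OC(c2ccc(OCOC)cc2OCOC)=CC([O-])=C1C(=O)OC | intermediate (not isolated)
20 | methyl 6-[2,4-bis(methoxymethoxy)phenyl]-2-(2,10-dimethyl-6-oxoundeca-2,9-dien-5-yl)-4-oxo-4H-pyran-3-carboxylate (racemic) | COC(=O)c1c(C(CC=C(C)C)C(=O)CCC=C(C)C)oc(-c2ccc(OCOC)cc2OCOC)cc1=O | intermediate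
21 | dilithium dianion of 20 (C8 extended enolate and C6 enolate) | [Li+].[Li+].COC(=O)C1=C([O-])C=C(c2ccc(OCOC)cc2OCOC)OC1=C(CC=C(C)C)C([O-])=CCC=C(C)C | intermediate (not isolated)
22 | 2-[2,4-bis(methoxymethoxy)phenyl]-7-hydroxy-6,8-bis(3-methylbut-2-en-1-yl)-4H-chromene-4,5(6H)-dione (racemic keto tautomer of 23) | CC(C)=CCC1C(=O)c2c(oc(-c3ccc(OCOC)cc3OCOC)cc2=O)C(CC=C(C)C)=C1O | intermediate (not isolated)
23 | 2-[2,4-bis(methoxymethoxy)phenyl]-5,7-dihydroxy-6,8-bis(3-methylbut-2-en-1-yl)-4H-chromen-4-one | CC(C)=CCc1c(O)c(CC=C(C)C)c2oc(-c3ccc(OCOC)cc3OCOC)cc(=O)c2c1O | intermediate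
24 | 2-(2,4-dihydroxyphenyl)-5,7-dihydroxy-6,8-bis(3-methylbut-2-en-1-yl)-4H-chromen-4-one | CC(C)=CCc1c(O)c(CC=C(C)C)c2oc(-c3ccc(O)cc3O)cc(=O)c2c1O | target

**Step count**
Total: 10 steps. Longest linear sequence: 8 steps (steps 1, 2, 3, 4, 5, 8, 9, 10).

**Steps most likely to fail**

Step 9. The second deprotonation at C6 may be incomplete, or the C7 enolate oxygen may acylate on the ester and lactonize to a fused 2-pyranone, both made worse by crowding from the C8 prenyl group. The fallback sets out from 9 and comes back at 23. Dienolate 11 is acylated with 18 (LiN(SiMe3)2, THF, −78 °C to 0 °C) to give methyl 6-[2,4-bis(methoxymethoxy)phenyl]-2-(6-methyl-2-oxohept-5-en-1-yl)-4-oxo-4H-pyran-3-carboxylate F1. This less hindered keto ester is closed under thermodynamic, chelating conditions (Mg(OMe)2, MeOH, reflux) to 2-[2,4-bis(methoxymethoxy)phenyl]-5,7-dihydroxy-6-(3-methylbut-2-en-1-yl)-4H-chromen-4-one F2. C-Prenylation of its phenoxide with 10 in aqueous KOH at the only free ring A carbon, C8, then gives 23; O-prenyl ethers are the expected by-products of this last operation.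

Step 4. The ynoyl chloride may suffer conjugate addition by pyridine or by the enolate carbon, and the acyclic ynone may close 5-exo-dig to an alkylidene furanone instead of the pyranone. The fallback sets out from 2 and comes back at 9, using an alkene in place of the alkyne. Knoevenagel–Doebner condensation of 2 with malonic acid (pyridine, piperidine cat., 90 °C) gives (2E)-3-[2,4-bis(methoxymethoxy)phenyl]prop-2-enoic acid F3. The same neutral chlorination gives (2E)-3-[2,4-bis(methoxymethoxy)phenyl]prop-2-enoyl chloride F4, and Rathke acylation of 6 (MgCl2, pyridine) gives methyl (4E)-2-acetyl-5-[2,4-bis(methoxymethoxy)phenyl]-3-oxopent-4-enoate F5. Oxa-Michael closure (NaOAc, MeOH, 60 °C) gives racemic methyl 2-[2,4-bis(methoxymethoxy)phenyl]-6-methyl-4-oxo-3,4-dihydro-2H-pyran-5-carboxylate F6, and dehydrogenation with DDQ (dioxane, 80 °C), as in the flavanone-to-flavone oxidation, gives 9.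

Step 8. The stabilized, secondary lateral dienolate may add too slowly to the amide, or early collapse of the adduct may lead to proton transfer that stalls conversion. The fallback sets out from 12 and 17 and comes back at 20. Ester 17 is reduced (i-Bu2AlH, CH2Cl2, −78 °C) to 5-methylhex-4-enal F7. Aldol addition of dienolate 19 to this more reactive electrophile at −78 °C, quenched cold with AcOH to prevent lactonization of the aldolate onto the ester, gives methyl 6-[2,4-bis(methoxymethoxy)phenyl]-2-(6-hydroxy-2,10-dimethylundeca-2,9-dien-5-yl)-4-oxo-4H-pyran-3-carboxylate F8 as a mixture of racemic diastereomers. Oxidation with Dess–Martin periodinane (NaHCO3, CH2Cl2) gives 20.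

**Further compounds**
F1 | step 9 | methyl 6-[2,4-bis(methoxymethoxy)phenyl]-2-(6-methyl-2-oxohept-5-en-1-yl)-4-oxo-4H-pyran-3-carboxylate | COC(=O)c1c(CC(=O)CCC=C(C)C)oc(-c2ccc(OCOC)cc2OCOC)cc1=O
F2 | step 9 | 2-[2,4-bis(methoxymethoxy)phenyl]-5,7-dihydroxy-6-(3-methylbut-2-en-1-yl)-4H-chromen-4-one | CC(C)=CCc1c(O)cc2oc(-c3ccc(OCOC)cc3OCOC)cc(=O)c2c1O
F3 | step 4 | (2E)-3-[2,4-bis(methoxymethoxy)phenyl]prop-2-enoic acid | OC(=O)/C=C/c1ccc(OCOC)cc1OCOC
F4 | step 4 | (2E)-3-[2,4-bis(methoxymethoxy)phenyl]prop-2-enoyl chloride | O=C(Cl)/C=C/c1ccc(OCOC)cc1OCOC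
F5 | step 4 | methyl (4E)-2-acetyl-5-[2,4-bis(methoxymethoxy)phenyl]-3-oxopent-4-enoate | COC(=O)C(C(C)=O)C(=O)/C=C/c1ccc(OCOC)cc1OCOC
F6 | step 4 | methyl 2-[2,4-bis(methoxymethoxy)phenyl]-6-methyl-4-oxo-3,4-dihydro-2H-pyran-5-carboxylate (racemic) | COC(=O)C1=C(C)OC(c2ccc(OCOC)cc2OCOC)CC1=O
F7 | step 8 | 5-methylhex-4-enal | CC(C)=CCCC=O
F8 | step 8 | methyl 6-[2,4-bis(methoxymethoxy)phenyl]-2-(6-hydroxy-2,10-dimethylundeca-2,9-dien-5-yl)-4-oxo-4H-pyran-3-carboxylate (racemic diastereomers) | COC(=O)c1c(C(CC=C(C)C)C(O)CCC=C(C)C)oc(-c2ccc(OCOC)cc2OCOC)cc1=O
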